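Two end percentages and one direction are asked of me, and I answer them by following one molecule of solid electrophile through each flask.

- part of the solid electrophile that has reacted (what has only dissolved counts as not reacted) at the end, north-west
- part of the solid electrophile that has reacted (what has only dissolved counts as not reacted) at the end, east
- what raising the equivalents of nucleophile from its lowest to its highest value here does to the part of the solid electrophile that has reacted (what has only dissolved counts as not reacted) (changes below 5 percentage points count as none) (it rises / it falls / no change)

| flask | solid electrophile | nucleophile | remark | time |
|---|---|---|---|---|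
| eta | 0.75 M | 1.5 equiv | run made earlier |  |
| north-west | 0.50 M | 1.50 equiv |  | 5.0 d |
| east | 0.50 M | 2.20 equiv |  | 5.0 d |

eta run (percent of the solid electrophile charged)

| time / h | solid electrophile / % | product / % |
|---|---|---|
| 2.00 | 98 | 1 |
| 3.00 | 98 | 1 |
| 5.00 | 96 | 0 |
| 8.00 | 92 | 5 |
| 15.0 | 80 | 9 |
| 25.0 | 71 | 14 |

(each reading ± 2 percentage points)

- at the start none of the solid electrophile is in solution
- what has only dissolved of solid electrophile counts as not reacted
- apart from what has only dissolved, what has gone from solid electrophile into another species counts as reacted, even if it can come back
- a reading or a percentage of product counts all its forms, free or not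

In the eta run the solid falls from 96 % at 5.00 h to 71 % at 25.0 h, while product reaches 14 %, and I read the gap as molecules that have dissolved and wait unreacted. If the solid leaves at the same absolute speed from a smaller charge, north-west and east empty in 2.22 d. But the last stretch, from 80 % to 71 %, looks slower, even with a scatter of 2 percentage points, so I carry the clearing time, the charge of solid over its late speed of leaving: 3.09 d, longer than my first figure and shorter than the 5.0 d allowed.

Over that stretch the waiting pool averages 13.0 % and product gains 5 points in 10.0 h, which reads as a pseudo-first-order life of 26.0 h for a dissolved molecule in eta. The average molecule leaves the solid at half the clearing time, so it spends 83.0 h in solution. Scaling the life to the charged nucleophile gives 39.0 h north-west and 26.6 h east, hence 88.1 % and 95.6 % reacted. The objection is that nucleophile is consumed, and the readings do not say how much of it: I guess one per reacted molecule and a mean over the run 0.5 equiv below the charge, so the lives stretch to 58.5 h and 34.4 h, and I commit to 75.8 % north-west and 91.0 % east, a rise of 15 points, beyond the 5 points that counts.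

The forecast gives 88 % and 97 %, with the trend: it rises. It reads the same gap differently, as “an intermediate or reversible adduct”, and it stands above my figures.

The flask gives 78.5 % north-west and 89.8 % east, a change of 11 points: it rises.

    electrophile + nucleophile → acid set free + product (k = 1.70 × 10⁻⁵ M⁻¹ s⁻¹)
    nucleophile + acid set free ⇌ protonated nucleophile, settled at all times (K = 1200 M⁻¹)
    nucleophile + acid set free ⇌ idle adduct A, settled at all times (K = 150 M⁻¹)
    solid electrophile ⇌ electrophile, rate k4*(cs4 - [electrophile]) while solid is left; crystals form when [electrophile] > cs4 (solubility = 0.390 M, k = 7.20 × 10⁻⁶ s⁻¹)
    electrophile + product ⇌ idle adduct B, settled at all times (K = 3.00 M⁻¹)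

My guess of one nucleophile per molecule was wrong: at 5.00 d north-west has lost 1.26 equiv of nucleophile, twice its product of 63.1 % of the charge, so the nearness of my two figures to the flask is luck and no check. North-west holds 13.0 % as solid at 2.50 d and 0 % at 5.00 d. The neighbour of east charged at 1.2 M, with the same equivalents, has a clearing time of 7.41 d, longer than the 5.0 d allowed, and at 5.00 d that flask still holds 14.7 % as solid.

(Readings and results stem from a simulated flask for substances that don't exist; noise was put on by code.)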